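**Retrosynthetic overview**
1. Target ⇐ its 7,8-bis-silyl ether ⇐ an open-chain aldehyde. The ten-membered carbocycle closes first at C5–C6 (alkenyl bromide + aldehyde, catalytic in chromium and nickel), and the γ-lactone closes onto the new C6 oxygen in the same flask.
2. Open chain ⇐ nickel-catalysed Nozaki–Hiyama–Kishi coupling at C9–C10 of a (Z)-alkenyl iodide with the eastern aldehyde, then isobutyrylation.
3. Eastern aldehyde (C6–C9, C11–C13) ⇐ L-erythrulose (supplies C8) + methyl propiolate, joined by a new CuH reductive aldol that builds the C7 quaternary carbinol.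
4. Western bromo-iodo-diene (C1–C5, C10, C14, C15) ⇐ pent-4-yn-1-ol (carboalumination/bromination, oxidation) + iodoethane (α-iodo ylide).
5. C7, C9 and C6 are each set by Felkin–Anh addition anti to the neighbouring C–OSi bond, relayed from C8.

Assumption and labels: atoms carry germacranolide numbers (C6 lactone CH–O, C7 tertiary carbinol, C8 free carbinol, C9 ester carbinol, C11–C13 methylene-lactone carbons); TES = triethylsilyl, TMS = trimethylsilyl, IPr = 1,3-bis(2,6-diisopropylphenyl)imidazol-2-ylidene.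

**Route**

Step 1
Reactants: 1 pent-4-yn-1-ol
Product: 3 (4E)-5-bromo-4-methylpent-4-en-1-ol, via alkenylalane 2 (not isolated)
Conditions: Me3Al (3 equiv), Cp2ZrCl2 (0.2 equiv), CH2Cl2, 0 °C to rt; then NBS, THF, −30 to 0 °C; aq. HCl
Reagents that add atoms: trimethylaluminium C[Al](C)C; N-bromosuccinimide O=C1CCC(=O)N1Br
Why: Negishi zirconium-catalysed carboalumination adds CH3 and Al syn across the alkyne with Al at the terminus, and bromodealumination retains geometry, which fixes the E C4=C5 alkene.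

Step 2
Reactants: 3 (4E)-5-bromo-4-methylpent-4-en-1-ol
Product: 4 (4E)-5-bromo-4-methylpent-4-enal
Conditions: Dess–Martin periodinane, CH2Cl2, 0 °C to rt
Reagents that add atoms: none
Why: Dess–Martin oxidation takes the primary alcohol to the aldehyde without touching the alkenyl bromide.

Step 3
Reactants: 5 iodoethane
Product: 6 ethyltriphenylphosphonium iodide
Conditions: PPh3, toluene, 90 °C
Reagents that add atoms: triphenylphosphine c1ccc(cc1)P(c1ccccc1)c1ccccc1
Why: SN2 quaternisation of the phosphine gives the phosphonium salt.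

Step 4
Reactants: 6 ethyltriphenylphosphonium iodide; 4 (4E)-5-bromo-4-methylpent-4-enal
Product: 10 (1E,5Z)-1-bromo-6-iodo-2-methylhepta-1,5-diene, via ethylide 7 (not isolated), via iodophosphonium iodide 8 (not isolated), via iodo ylide 9 (not isolated)
Conditions: n-BuLi, THF, rt; I2, −78 °C; NaN(SiMe3)2, −20 °C; then 4, −78 °C to rt
Reagents that add atoms: iodine II
Why: Stork–Zhao-type Wittig olefination, in which the α-iodo ylide reacts through the kinetic cis-oxaphosphetane to give the Z 2-iodoalk-2-ene (iodine cis to the chain), the geometry later carried into C1=C10.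

Step 5
Reactants: 11 L-erythrulose
Product: 12 (3S)-1,3,4-tris(triethylsilyloxy)butan-2-one
Conditions: TESCl (3.5 equiv), imidazole, DMF, 0 °C to rt
Reagents that add atoms: chlorotriethylsilane CC[Si](Cl)(CC)CC
Why: Imidazole-promoted O-silylation caps all three hydroxyls under conditions too mild to epimerise C8 next to the ketone.

Step 6
Reactants: 12 (3S)-1,3,4-tris(triethylsilyloxy)butan-2-one; 13 methyl prop-2-ynoate
Product: 14 methyl 2-[(2S,3S)-1,2,3,4-tetrakis(triethylsilyloxy)butan-2-yl]prop-2-enoate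
Conditions: (IPr)CuCl (5 mol %), NaOt-Bu (5 mol %), 13 (1.3 equiv), Et3SiH (1.3 equiv, slow addition), toluene, −40 to 0 °C
Reagents that add atoms: triethylsilane CC[SiH](CC)CC
Why: Proposed new method: copper hydride-catalysed reductive aldol (formal Morita–Baylis–Hillman) addition of a propiolate to a ketone with in situ O-silylation; (IPr)Cu–H delivers hydride to the β-carbon of 13 to give an α-cuprio acrylate/copper allenolate, which attacks the electron-poor α,α'-bis(silyloxy) ketone through C11 anti to the C8–OSi bond (polar Felkin–Anh, giving the 7,8-syn arrangement of the target), and σ-bond metathesis of the tertiary copper alkoxide with Et3SiH releases the TES ether and regenerates Cu–H; the closest known reaction types are CuH-catalysed reductive aldol additions of acrylates and allenoates to ketones and the stoichiometric vinylalumination of propiolates.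

Step 7
Reactants: 14 methyl 2-[(2S,3S)-1,2,3,4-tetrakis(triethylsilyloxy)butan-2-yl]prop-2-enoate
Product: 16 methyl 2-[(2S,3R)-4-oxo-1,2,3-tris(triethylsilyloxy)butan-2-yl]prop-2-enoate, via alkoxysulfonium chloride 15 (not isolated)
Conditions: (COCl)2 (1.2 equiv), DMSO, CH2Cl2, −78 to −45 °C; Et3N, −78 to 0 °C
Reagents that add atoms: none
Why: Swern-type oxidative desilylation turns a primary TES ether directly into the aldehyde; the C9 ether reacts ahead of the neopentyl C6 ether, secondary and tertiary ethers are inert, and the cold conditions keep C8 intact.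

Step 8
Reactants: 16 methyl 2-[(2S,3R)-4-oxo-1,2,3-tris(triethylsilyloxy)butan-2-yl]prop-2-enoate; 10 (1E,5Z)-1-bromo-6-iodo-2-methylhepta-1,5-diene
Product: 18 methyl 2-[(2S,3S,4S,5Z,9E)-10-bromo-4-hydroxy-5,9-dimethyl-1,2,3-tris(triethylsilyloxy)deca-5,9-dien-2-yl]prop-2-enoate, via alkenylchromium dichloride 17 (not isolated)
Conditions: 10 (1.5 equiv), CrCl2 (4 equiv), NiCl2 (2 mol %), DMSO/THF, rt
Reagents that add atoms: none
Why: Nickel-catalysed, chromium-mediated Nozaki–Hiyama–Kishi coupling, in which zerovalent nickel inserts into C–I far faster than into C–Br, the alkenylchromium adds only to the aldehyde with retention of the Z geometry, and Felkin–Anh attack anti to the C8–OSi bond gives the 8,9-anti (9S) alcohol.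

Step 9
Reactants: 18 methyl 2-[(2S,3S,4S,5Z,9E)-10-bromo-4-hydroxy-5,9-dimethyl-1,2,3-tris(triethylsilyloxy)deca-5,9-dien-2-yl]prop-2-enoate; 19 2-methylpropanoyl chloride
Product: 20 methyl 2-[(2S,3S,4S,5Z,9E)-10-bromo-5,9-dimethyl-4-(2-methylpropanoyloxy)-1,2,3-tris(triethylsilyloxy)deca-5,9-dien-2-yl]prop-2-enoate
Conditions: pyridine, DMAP (cat.), CH2Cl2, 0 °C to rt
Reagents that add atoms: none
Why: DMAP-catalysed acylation esterifies the only free hydroxyl and installs the final isobutyrate before it can lactonise onto the acrylate.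

Step 10
Reactants: 20 methyl 2-[(2S,3S,4S,5Z,9E)-10-bromo-5,9-dimethyl-4-(2-methylpropanoyloxy)-1,2,3-tris(triethylsilyloxy)deca-5,9-dien-2-yl]prop-2-enoate
Product: 22 methyl 2-[(2R,3S,4S,5Z,9E)-10-bromo-5,9-dimethyl-4-(2-methylpropanoyloxy)-1-oxo-2,3-bis(triethylsilyloxy)deca-5,9-dien-2-yl]prop-2-enoate, via alkoxysulfonium chloride 21 (not isolated)
Conditions: (COCl)2 (2 equiv), DMSO, CH2Cl2, −78 to −30 °C; Et3N, −78 to 0 °C
Reagents that add atoms: none
Why: The same Swern-type oxidative desilylation converts the one remaining primary TES ether into the C6 aldehyde without passing through a free C6 alcohol that would lactonise; the aldehyde has no α-hydrogen.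

Step 11
Reactants: 22 methyl 2-[(2R,3S,4S,5Z,9E)-10-bromo-5,9-dimethyl-4-(2-methylpropanoyloxy)-1-oxo-2,3-bis(triethylsilyloxy)deca-5,9-dien-2-yl]prop-2-enoate
Product: 25 (3aS,4S,5S,6Z,10E,11aS)-6,10-dimethyl-3-methylidene-2-oxo-3a,4-bis(triethylsilyloxy)-2,3,3a,4,5,8,9,11a-octahydrocyclodeca[b]furan-5-yl 2-methylpropanoate, via TMS ether 23 (not isolated), via hydroxy ester 24 (not isolated)
Conditions: CrCl2 (20 mol %), NiCl2 (5 mol %), Mn powder (3 equiv), Me3SiCl (2.5 equiv), DMF/DME, 50 °C, slow addition (2 mM); then 10% aq. citric acid, THF, rt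
Reagents that add atoms: none
Why: Intramolecular Nozaki–Hiyama–Kishi coupling catalytic in chromium and nickel (Mn/Me3SiCl turnover) closes the ten-membered ring at C5–C6 with retention of the E alkene; Felkin–Anh addition anti to the C7–OSi bond, with the ring tether C8 in the inside position, sets C6 (S), and after O–TMS cleavage the γ-hydroxy ester lactonises to the trans-fused methylene lactone.

Step 12
Reactants: 25 (3aS,4S,5S,6Z,10E,11aS)-6,10-dimethyl-3-methylidene-2-oxo-3a,4-bis(triethylsilyloxy)-2,3,3a,4,5,8,9,11a-octahydrocyclodeca[b]furan-5-yl 2-methylpropanoate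
Product: 26 (3aR,4S,5S,6Z,10E,11aS)-3a,4-dihydroxy-6,10-dimethyl-3-methylidene-2-oxo-2,3,3a,4,5,8,9,11a-octahydrocyclodeca[b]furan-5-yl 2-methylpropanoate (CNP0301808.4)
Conditions: HF·pyridine, pyridine, THF, 0 °C to rt
Reagents that add atoms: none
Why: Fluoride-mediated desilylation under weakly acidic, base-free conditions frees the C7 and C8 hydroxyls without acyl migration, translactonisation or conjugate addition to the methylene lactone.

**Compound list**
1 | pent-4-yn-1-ol | C#CCCCO | starting material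
2 | alkenylalane, dimethyl[(1E)-5-(dimethylalumanyloxy)-2-methylpent-1-en-1-yl]alumane | C[Al](C)OCCC/C(C)=C/[Al](C)C | intermediate
3 | (4E)-5-bromo-4-methylpent-4-en-1-ol | OCCC/C(C)=C/Br | intermediate
4 | (4E)-5-bromo-4-methylpent-4-enal | O=CCC/C(C)=C/Br | intermediate
5 | iodoethane | CCI | starting material
6 | ethyltriphenylphosphonium iodide | CC[P+](c1ccccc1)(c1ccccc1)c1ccccc1.[I-] | intermediate
7 | ethylidene(triphenyl)phosphorane | CC=P(c1ccccc1)(c1ccccc1)c1ccccc1 | intermediate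
8 | (1-iodoethyl)triphenylphosphonium iodide | CC(I)[P+](c1ccccc1)(c1ccccc1)c1ccccc1.[I-] | intermediate
9 | (1-iodoethylidene)triphenylphosphorane | CC(I)=P(c1ccccc1)(c1ccccc1)c1ccccc1 | intermediate
10 | (1E,5Z)-1-bromo-6-iodo-2-methylhepta-1,5-diene | Br/C=C(\C)CC/C=C(\I)C | intermediate
11 | L-erythrulose, (3S)-1,3,4-trihydroxybutan-2-one | OCC(=O)[C@@H](O)CO | starting material
12 | (3S)-1,3,4-tris(triethylsilyloxy)butan-2-one | CC[Si](CC)(CC)OCC(=O)[C@@H](O[Si](CC)(CC)CC)CO[Si](CC)(CC)CC | intermediate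
13 | methyl prop-2-ynoate (methyl propiolate) | C#CC(=O)OC | starting material
14 | methyl 2-[(2S,3S)-1,2,3,4-tetrakis(triethylsilyloxy)butan-2-yl]prop-2-enoate | C=C(C(=O)OC)[C@@](CO[Si](CC)(CC)CC)(O[Si](CC)(CC)CC)[C@@H](O[Si](CC)(CC)CC)CO[Si](CC)(CC)CC | intermediate
15 | C9 alkoxysulfonium chloride of 14 (C9–O–S+Me2 in place of C9–OTES) | C=C(C(=O)OC)[C@@](CO[Si](CC)(CC)CC)(O[Si](CC)(CC)CC)[C@@H](O[Si](CC)(CC)CC)CO[S+](C)C.[Cl-] | intermediate
16 | methyl 2-[(2S,3R)-4-oxo-1,2,3-tris(triethylsilyloxy)butan-2-yl]prop-2-enoate | C=C(C(=O)OC)[C@@](CO[Si](CC)(CC)CC)(O[Si](CC)(CC)CC)[C@@H](O[Si](CC)(CC)CC)C=O | intermediate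
17 | dichloro[(2Z,6E)-7-bromo-6-methylhepta-2,6-dien-2-yl]chromium | Br/C=C(\C)CC/C=C(\[Cr](Cl)Cl)C | intermediate
18 | methyl 2-[(2S,3S,4S,5Z,9E)-10-bromo-4-hydroxy-5,9-dimethyl-1,2,3-tris(triethylsilyloxy)deca-5,9-dien-2-yl]prop-2-enoate | C=C(C(=O)OC)[C@@](CO[Si](CC)(CC)CC)(O[Si](CC)(CC)CC)[C@@H](O[Si](CC)(CC)CC)[C@@H](O)/C(C)=C\CC/C(C)=C/Br | intermediate
19 | 2-methylpropanoyl chloride (isobutyryl chloride) | CC(C)C(Cl)=O | starting material
20 | methyl 2-[(2S,3S,4S,5Z,9E)-10-bromo-5,9-dimethyl-4-(2-methylpropanoyloxy)-1,2,3-tris(triethylsilyloxy)deca-5,9-dien-2-yl]prop-2-enoate | C=C(C(=O)OC)[C@@](CO[Si](CC)(CC)CC)(O[Si](CC)(CC)CC)[C@@H](O[Si](CC)(CC)CC)[C@@H](OC(=O)C(C)C)/C(C)=C\CC/C(C)=C/Br | intermediate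
21 | C6 alkoxysulfonium chloride of 20 (C6–O–S+Me2 in place of C6–OTES) | C=C(C(=O)OC)[C@@](CO[S+](C)C)(O[Si](CC)(CC)CC)[C@@H](O[Si](CC)(CC)CC)[C@@H](OC(=O)C(C)C)/C(C)=C\CC/C(C)=C/Br.[Cl-] | intermediate
22 | methyl 2-[(2R,3S,4S,5Z,9E)-10-bromo-5,9-dimethyl-4-(2-methylpropanoyloxy)-1-oxo-2,3-bis(triethylsilyloxy)deca-5,9-dien-2-yl]prop-2-enoate | C=C(C(=O)OC)[C@@](C=O)(O[Si](CC)(CC)CC)[C@@H](O[Si](CC)(CC)CC)[C@@H](OC(=O)C(C)C)/C(C)=C\CC/C(C)=C/Br | intermediate
23 | methyl 2-[(1S,2S,3E,7Z,9S,10S)-4,8-dimethyl-9-(2-methylpropanoyloxy)-1,10-bis(triethylsilyloxy)-2-(trimethylsilyloxy)cyclodeca-3,7-dien-1-yl]prop-2-enoate | C=C(C(=O)OC)[C@@]1(O[Si](CC)(CC)CC)[C@@H](O[Si](CC)(CC)CC)[C@@H](OC(=O)C(C)C)/C(C)=C\CC/C(C)=C/[C@@H]1O[Si](C)(C)C | intermediate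
24 | methyl 2-[(1S,2S,3E,7Z,9S,10S)-2-hydroxy-4,8-dimethyl-9-(2-methylpropanoyloxy)-1,10-bis(triethylsilyloxy)cyclodeca-3,7-dien-1-yl]prop-2-enoate | C=C(C(=O)OC)[C@@]1(O[Si](CC)(CC)CC)[C@@H](O[Si](CC)(CC)CC)[C@@H](OC(=O)C(C)C)/C(C)=C\CC/C(C)=C/[C@@H]1O | intermediate
25 | (3aS,4S,5S,6Z,10E,11aS)-6,10-dimethyl-3-methylidene-2-oxo-3a,4-bis(triethylsilyloxy)-2,3,3a,4,5,8,9,11a-octahydrocyclodeca[b]furan-5-yl 2-methylpropanoate | C=C1C(=O)O[C@H]2/C=C(\C)CC/C=C(/C)[C@H](OC(=O)C(C)C)[C@H](O[Si](CC)(CC)CC)[C@]12O[Si](CC)(CC)CC | intermediate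
26 | (3aR,4S,5S,6Z,10E,11aS)-3a,4-dihydroxy-6,10-dimethyl-3-methylidene-2-oxo-2,3,3a,4,5,8,9,11a-octahydrocyclodeca[b]furan-5-yl 2-methylpropanoate | C=C1C(=O)O[C@H]2/C=C(\C)CC/C=C(/C)[C@H](OC(=O)C(C)C)[C@H](O)[C@]12O | target

**Step count and risks**
Total steps: 12. Longest linear sequence: 8 (steps 5–12; the western branch, steps 1, 2, 4 and 8–12, is equally long), which is two thirds of the total.

Steps most likely to fail:

Step 6 (proposed new reaction). The risks are direct CuH reduction of the ketone, over-reduction of the product acrylate, and slow silyl transfer to the tertiary copper alkoxide. The fallback uses known chemistry, sets out from 12 and 13 and comes back at 14. Hydroalumination of 13 with i-Bu2AlH and N-methylmorpholine N-oxide (THF, 0 °C) gives [1-(methoxycarbonyl)ethenyl]bis(2-methylpropyl)aluminium F1. Stoichiometric vinylalumination of 12 with it (−78 to 0 °C, same Felkin–Anh sense) gives the tertiary alcohol methyl 2-[(2S,3S)-2-hydroxy-1,3,4-tris(triethylsilyloxy)butan-2-yl]prop-2-enoate F2. Silylation with TESOTf and 2,6-lutidine (CH2Cl2, −78 °C) then gives 14.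

Step 7 (site selection between two primary TES ethers). The fallback sets out from 14 and comes back at 16. The selection is moved from the oxidation to a deprotection that can be stopped early and recycled: HF·pyridine/pyridine (THF, −20 °C, partial conversion) frees the less hindered C9 hydroxyl to give methyl 2-[(2S,3S)-4-hydroxy-1,2,3-tris(triethylsilyloxy)butan-2-yl]prop-2-enoate F3. Immediate Dess–Martin oxidation of F3 gives 16.

Step 11 (ring closure and C6 configuration). The fallback sets out from 23 and comes back at 24; it sets C6 by ketone reduction instead of by the C–C bond formation. The chromium/nickel reaction is worked up without acid, so that 23 is isolated together with its C6 epimer, methyl 2-[(1S,2R,3E,7Z,9S,10S)-4,8-dimethyl-9-(2-methylpropanoyloxy)-1,10-bis(triethylsilyloxy)-2-(trimethylsilyloxy)cyclodeca-3,7-dien-1-yl]prop-2-enoate F4. Pyridinium chlorochromate, [C5H5NH][CrO3Cl], with NaOAc in CH2Cl2 oxidises both silyl ethers directly to the single enone methyl 2-[(1R,3E,7Z,9S,10S)-4,8-dimethyl-9-(2-methylpropanoyloxy)-2-oxo-1,10-bis(triethylsilyloxy)cyclodeca-3,7-dien-1-yl]prop-2-enoate F5. Reagent-controlled CBS reduction (BH3·SMe2, with the oxazaborolidine enantiomer that a two-run screen shows to give the 6S alcohol) returns 24, which lactonises to 25 as in step 11.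

**Further compounds**
F1 | step 6 | [1-(methoxycarbonyl)ethenyl]bis(2-methylpropyl)aluminium | C=C(C(=O)OC)[Al](CC(C)C)CC(C)C
F2 | step 6 | methyl 2-[(2S,3S)-2-hydroxy-1,3,4-tris(triethylsilyloxy)butan-2-yl]prop-2-enoate | C=C(C(=O)OC)[C@@](CO[Si](CC)(CC)CC)(O)[C@@H](O[Si](CC)(CC)CC)CO[Si](CC)(CC)CC
F3 | step 7 | methyl 2-[(2S,3S)-4-hydroxy-1,2,3-tris(triethylsilyloxy)butan-2-yl]prop-2-enoate | C=C(C(=O)OC)[C@@](CO[Si](CC)(CC)CC)(O[Si](CC)(CC)CC)[C@@H](O[Si](CC)(CC)CC)CO
F4 | step 11 | methyl 2-[(1S,2R,3E,7Z,9S,10S)-4,8-dimethyl-9-(2-methylpropanoyloxy)-1,10-bis(triethylsilyloxy)-2-(trimethylsilyloxy)cyclodeca-3,7-dien-1-yl]prop-2-enoate | C=C(C(=O)OC)[C@@]1(O[Si](CC)(CC)CC)[C@@H](O[Si](CC)(CC)CC)[C@@H](OC(=O)C(C)C)/C(C)=C\CC/C(C)=C/[C@H]1O[Si](C)(C)C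
F5 | step 11 | methyl 2-[(1R,3E,7Z,9S,10S)-4,8-dimethyl-9-(2-methylpropanoyloxy)-2-oxo-1,10-bis(triethylsilyloxy)cyclodeca-3,7-dien-1-yl]prop-2-enoate | C=C(C(=O)OC)[C@@]1(O[Si](CC)(CC)CC)[C@@H](O[Si](CC)(CC)CC)[C@@H](OC(=O)C(C)C)/C(C)=C\CC/C(C)=C/C1=O
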